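The flavone is cut through ring C at three bonds: C4a–C4, C4–C3 and O1–C2. The feature exploited is that C4 is a single carbonyl carbon lying between aryl carbon C4a of ring A (ortho to the C8a oxygen and next to the unsubstituted C5) and the C3–C2 pair carrying ring B, a pattern that maps onto an ortho-iodophenol, carbon monoxide and a terminal aryl acetylene. One palladium-catalysed carbonylative coupling joins rings A and B and closes the pyranone in the same flask. Its precursors are 6-iodo-2,3,4-trimethoxyphenol and a MOM-protected 3-hydroxy-4,5-dimethoxyphenylacetylene, each two steps from a commercial benzaldehyde; acid then frees the ring B phenol.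

Key step: step 5

Remark: enaminone 10 is drawn as the E isomer expected from amine addition to an ynone; either geometry should close to the same ring, because both substituents on the amine-bearing carbon lie outside the ring being formed.

Step 1
Reactants: 1 2,3,4-trimethoxybenzaldehyde
Product: 3 2,3,4-trimethoxyphenol, via 2,3,4-trimethoxyphenyl formate 2 (not isolated)
Conditions: mCPBA, CH2Cl2, 0 °C to rt; aqueous NaHCO3 wash; then K2CO3 (cat.), MeOH, rt
Reagents that add atoms: 3-chloroperoxybenzoic acid (mCPBA), OOC(=O)c1cccc(Cl)c1
Why: Baeyer–Villiger (Dakin-type) oxidation, in which the electron-rich aryl group with ortho and para methoxy donors migrates in preference to hydride to give formate 2, which base-catalysed methanolysis then cleaves to the phenol.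

Step 2
Reactants: 3 2,3,4-trimethoxyphenol
Product: 4 6-iodo-2,3,4-trimethoxyphenol
Conditions: I2, NaHCO3, THF/H2O, 0 °C to rt
Reagents that add atoms: iodine, II
Why: Electrophilic aromatic iodination, in which the hydroxyl group (partly as phenoxide under bicarbonate) is the strongest activator and, with its para position blocked by methoxy, should direct iodine to the free ortho carbon C6 instead of C5, which is only ortho to a methoxy group.

Step 3
Reactants: 5 3-hydroxy-4,5-dimethoxybenzaldehyde
Product: 6 3,4-dimethoxy-5-(methoxymethoxy)benzaldehyde
Conditions: MOMCl, iPr2NEt, CH2Cl2, 0 °C to rt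
Reagents that add atoms: chloromethyl methyl ether (MOMCl), COCCl
Why: Williamson-type O-alkylation of the phenol with the reactive alpha-chloro ether gives the MOM acetal, which is stable to the basic conditions of the next two steps and leaves the non-enolisable aldehyde untouched.

Step 4
Reactants: 6 3,4-dimethoxy-5-(methoxymethoxy)benzaldehyde
Product: 7 5-ethynyl-1,2-dimethoxy-3-(methoxymethoxy)benzene
Conditions: dimethyl (1-diazo-2-oxopropyl)phosphonate, K2CO3, MeOH, 0 °C to rt
Reagents that add atoms: dimethyl (1-diazo-2-oxopropyl)phosphonate (Ohira–Bestmann reagent), COP(=O)(OC)C(=[N+]=[N-])C(C)=O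
Why: Seyferth–Gilbert homologation in the Ohira–Bestmann variant, in which methanolysis of the reagent releases the diazomethylphosphonate anion that adds to the aldehyde, eliminates dimethyl phosphate in a Horner–Wadsworth–Emmons manner and loses nitrogen with a 1,2-hydride shift to give the terminal alkyne under mild base that the MOM ether tolerates.

Step 5
Reactants: 4 6-iodo-2,3,4-trimethoxyphenol; 7 5-ethynyl-1,2-dimethoxy-3-(methoxymethoxy)benzene; 8 carbon monoxide
Product: 11 2-[3,4-dimethoxy-5-(methoxymethoxy)phenyl]-6,7,8-trimethoxy-4H-chromen-4-one, via hydroxyaryl ynone 9 (not isolated), via diethylamino enone 10 (not isolated)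
Conditions: PdCl2(dppf) (5 mol%), CO (20 atm), Et2NH, 120 °C, autoclave
Reagents that add atoms: none
Why: Zerovalent palladium formed in situ from PdCl2(dppf) (dppf = 1,1'-bis(diphenylphosphino)ferrocene) adds oxidatively to the C–I bond of 4, CO inserts to give an aroylpalladium iodide, and coupling with the acetylide of 7 followed by reductive elimination gives ynone 9, so that the C4a–C4 and C4–C3 bonds form around the CO carbon. Diethylamine then adds in conjugate fashion to 9 to give enaminone 10, and the phenol oxygen attacks the amine-bearing carbon and expels diethylamine, forming O1–C2. Ring C, the only ring made in the route, is thus closed by a 6-endo addition–elimination, a net 6-endo-dig closure of the ynone. The closest known reaction type is the palladium-catalysed carbonylative Sonogashira annulation of ortho-iodophenols with terminal aryl acetylenes in a secondary amine. No stereocentre is created. The step needs CO uptake before alkynylation (direct coupling would end in a 2-arylbenzofuran) and six- over five-membered closure (the aurone): CO pressure, copper-free conditions and the electron-rich aryl–palladium bond favour insertion, the enaminone leaves the beta carbon as the only site open to the phenol, and the MOM ether keeps the ring B phenol away from the aroylpalladium.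

Step 6
Reactants: 11 2-[3,4-dimethoxy-5-(methoxymethoxy)phenyl]-6,7,8-trimethoxy-4H-chromen-4-one
Product: 12 2-(3-hydroxy-4,5-dimethoxyphenyl)-6,7,8-trimethoxy-4H-chromen-4-one (target flavone CNP0265341.0)
Conditions: HCl (cat.), MeOH/THF, 50 °C
Reagents that add atoms: none
Why: Acid-catalysed acetal exchange (MOM ether cleavage) transfers the methoxymethyl group to methanol and frees the phenol, while the aryl methyl ethers and the flavone core, which has no chelated 5-methoxy group prone to loss, should be inert to dilute acid.

Compound list
1 | 2,3,4-trimethoxybenzaldehyde | COc1ccc(C=O)c(OC)c1OC | starting material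
2 | 2,3,4-trimethoxyphenyl formate | COc1ccc(OC=O)c(OC)c1OC | intermediate (not isolated)
3 | 2,3,4-trimethoxyphenol | COc1ccc(O)c(OC)c1OC | intermediate
4 | 6-iodo-2,3,4-trimethoxyphenol | COc1cc(I)c(O)c(OC)c1OC | intermediate
5 | 3-hydroxy-4,5-dimethoxybenzaldehyde | COc1cc(C=O)cc(O)c1OC | starting material
6 | 3,4-dimethoxy-5-(methoxymethoxy)benzaldehyde | COCOc1cc(C=O)cc(OC)c1OC | intermediate
7 | 5-ethynyl-1,2-dimethoxy-3-(methoxymethoxy)benzene | C#Cc1cc(OC)c(OC)c(OCOC)c1 | intermediate
8 | carbon monoxide | [C-]#[O+] | starting material
9 | 3-[3,4-dimethoxy-5-(methoxymethoxy)phenyl]-1-(2-hydroxy-3,4,5-trimethoxyphenyl)prop-2-yn-1-one | COCOc1cc(C#CC(=O)c2cc(OC)c(OC)c(OC)c2O)cc(OC)c1OC | intermediate (not isolated)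
10 | (E)-3-(diethylamino)-3-[3,4-dimethoxy-5-(methoxymethoxy)phenyl]-1-(2-hydroxy-3,4,5-trimethoxyphenyl)prop-2-en-1-one | CCN(CC)/C(=C/C(=O)c1cc(OC)c(OC)c(OC)c1O)c1cc(OC)c(OC)c(OCOC)c1 | intermediate (not isolated)
11 | 2-[3,4-dimethoxy-5-(methoxymethoxy)phenyl]-6,7,8-trimethoxy-4H-chromen-4-one | COCOc1cc(-c2cc(=O)c3cc(OC)c(OC)c(OC)c3o2)cc(OC)c1OC | intermediate
12 | 2-(3-hydroxy-4,5-dimethoxyphenyl)-6,7,8-trimethoxy-4H-chromen-4-one | COc1cc(-c2cc(=O)c3cc(OC)c(OC)c(OC)c3o2)cc(O)c1OC | target

Total step count: 6
Longest linear sequence: 4 steps (steps 1, 2, 5, 6 from 1; equally steps 3, 4, 5, 6 from 5)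

Steps most likely to fail

1. Step 5. Diethylamine may capture the aroylpalladium faster than the acetylide does (amide formation), coupling may occur without CO uptake and end in benzofuran closure, or the ynone may close in the five-membered mode. The fallback gives up CO as the source of C4 and builds ring C by the chalcone route. It sets out from phenol 3 and aldehyde 6. C-Acetylation of 3 ortho to the hydroxyl with AcOH and BF3·OEt2 at 90 °C (Fries-type acylation) should give 1-(2-hydroxy-3,4,5-trimethoxyphenyl)ethanone F1. Claisen–Schmidt condensation of this ketone with 6 (KOH, EtOH, rt) should give (E)-3-[3,4-dimethoxy-5-(methoxymethoxy)phenyl]-1-(2-hydroxy-3,4,5-trimethoxyphenyl)prop-2-en-1-one F2. Oxidative cyclisation of the 2'-hydroxychalcone with I2 (cat.) in DMSO at 120 °C returns to the route at 11; any material that loses the MOM group under these conditions is already 12.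

2. Step 2. Iodination may take place in part at C5, ortho to the 4-methoxy group, a second iodine may be introduced, or iodine may oxidise the electron-rich phenol. The fallback replaces electrophilic substitution by directed ortho-metalation and sets out from 3. Protection with MOMCl and iPr2NEt should give 1,2,3-trimethoxy-4-(methoxymethoxy)benzene F3. Lithiation with n-BuLi and TMEDA in THF at 0 °C, directed by the chelating OMOM group in preference to methoxy, and quenching with I2 should give 1-iodo-3,4,5-trimethoxy-2-(methoxymethoxy)benzene F4. Cleavage of the acetal with HCl in MeOH returns to the route at 4.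

3. Step 4. Addition of the diazophosphonate anion to the electron-rich aldehyde may be slow, so that base-mediated decay of the reagent outruns the homologation and conversion stays incomplete. The fallback is the two-stage Corey–Fuchs sequence from 6. Treatment with CBr4 and PPh3 in CH2Cl2 at 0 °C should give 5-(2,2-dibromoethenyl)-1,2-dimethoxy-3-(methoxymethoxy)benzene F5. Treatment with n-BuLi (2.2 equiv) in THF at −78 °C, through bromine–lithium exchange and 1,2-shift, followed by aqueous NH4Cl, returns to the route at 7.

Further compounds
F1 | step 5 | 1-(2-hydroxy-3,4,5-trimethoxyphenyl)ethanone | CC(=O)c1cc(OC)c(OC)c(OC)c1O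
F2 | step 5 | (E)-3-[3,4-dimethoxy-5-(methoxymethoxy)phenyl]-1-(2-hydroxy-3,4,5-trimethoxyphenyl)prop-2-en-1-one | COCOc1cc(/C=C/C(=O)c2cc(OC)c(OC)c(OC)c2O)cc(OC)c1OC
F3 | step 2 | 1,2,3-trimethoxy-4-(methoxymethoxy)benzene | COCOc1ccc(OC)c(OC)c1OC
F4 | step 2 | 1-iodo-3,4,5-trimethoxy-2-(methoxymethoxy)benzene | COCOc1c(I)cc(OC)c(OC)c1OC
F5 | step 4 | 5-(2,2-dibromoethenyl)-1,2-dimethoxy-3-(methoxymethoxy)benzene | COCOc1cc(C=C(Br)Br)cc(OC)c1OC
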